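The cyclopentane core has two adjacent quaternary carbons with cis methyls: ring C1 (methyl, acyl) and ring C2 (methyl, CH2 arm). They are traced to the two alkene carbons of enone 4, a cyclopentenone fused to a cyclopentene through its tetrasubstituted C=C. The ketone-bearing ring is a disposable scaffold: cutting it later between the carbonyl carbon and its α-CH2 leaves the acyl carbon on C1 and the two-carbon arm on C2. One pot adds methyl enantioselectively to the β fusion carbon and methylates the bridgehead enolate, making both C–CH3 bonds and both stereocentres; the cis-only bicyclo[3.3.0]octane fusion forces the methyls cis.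

Key step: step 2

Remark: the stereocentres formed at C3 of 10, at C2 of 13 and at the carbinol carbon of 24 are all destroyed later, so these compounds are carried as epimer mixtures and drawn without configuration there. Bicyclo[3.3.0]octane numbering (C1/C5 ring fusion, C2 carbonyl) is used for 4–13.

Step 1
Reactants: 1 cyclopentene; 2 acrylic acid
Product: 4 bicyclo[3.3.0]oct-1(5)-en-2-one, via cyclopent-1-enyl vinyl ketone 3 (not isolated)
Conditions: PPA, 60 °C
Reagents that add atoms: acrylic acid 2, C=CC(=O)O
Why: PPA turns acrylic acid into a mixed anhydride that acylates cyclopentene (Friedel–Crafts-type alkene acylation) to dienone 3, whose protonated form undergoes Nazarov 4π-electrocyclisation and proton loss to the most substituted, ring-fusion enone; no stereocentre is formed.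

Step 2
Reactants: 4 bicyclo[3.3.0]oct-1(5)-en-2-one; 5 methylmagnesium bromide; 6 iodomethane
Product: 8 (1R,5R)-1,5-dimethylbicyclo[3.3.0]octan-2-one, via bromomagnesium (5R)-5-methylbicyclo[3.3.0]oct-1-en-2-olate 7 (not isolated)
Conditions: Cu(OTf)2 (5 mol%), chiral N-mesityl-N′-(1-hydroxy-4-methylpent-2-yl)imidazolinium salt (6 mol%), MeMgBr (slow addition), Et2O, −30 → 0 °C; then MeI (excess), DMPU, 0 °C → rt
Reagents that add atoms: methylmagnesium bromide 5, C[Mg]Br; iodomethane 6, CI
Why: Proposed new method: a chiral NHC–Cu(I)–methyl species formed from 5 should bind the enone π-bond, add oxidatively to give a Cu(III) β-adduct and eliminate reductively to make the C5–CH3 bond, leaving magnesium enolate 7, which DMPU activates for C-methylation at C1 by 6. The closest known reaction type is the NHC–copper-catalysed asymmetric conjugate addition of Grignard reagents to β-substituted cycloalkenones, which builds quaternary centres and permits enolate trapping, together with stoichiometric cuprate addition–alkylation of ring-fused enones; an unactivated tetrasubstituted enone has not been shown in the catalytic asymmetric manifold. No ring is closed. C5 is set by the ligand, which selects the enone face (both ligand antipodes are accessible, and the one that delivers 5R is to be chosen by screening); C1 is set by the substrate, because a bicyclo[3.3.0]octane can only be cis-fused, so the electrophile must enter cis to the C5 methyl. The step needs 1,4- over 1,2-addition (copper catalysis, slow Grignard addition, ether solvent), C- over O-alkylation, and methylation at C1 only; the last is secured because conjugate addition generates the bridgehead enolate regiospecifically and excess MeI should outrun proton transfer to C3.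

Step 3
Reactants: 8 (1R,5R)-1,5-dimethylbicyclo[3.3.0]octan-2-one
Product: 10 (1R,5R)-3-hydroxy-1,5-dimethylbicyclo[3.3.0]octan-2-one (C3 epimers), via potassium (1R,5R)-1,5-dimethylbicyclo[3.3.0]oct-2-en-2-olate 9 (not isolated)
Conditions: KHMDS, THF, −78 °C; 2-(phenylsulfonyl)-3-phenyloxaziridine, −78 °C; aq NH4Cl
Reagents that add atoms: 2-(phenylsulfonyl)-3-phenyloxaziridine, O=S(=O)(c1ccccc1)N1OC1c1ccccc1
Why: Enolate hydroxylation with an N-sulfonyloxaziridine: C3 is the only enolisable position (C1 is quaternary) and the potassium enolate attacks the electrophilic oxygen; the C3 configuration is uncontrolled and irrelevant because C3 becomes the aldehyde carbon.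

Step 4
Reactants: 10 (1R,5R)-3-hydroxy-1,5-dimethylbicyclo[3.3.0]octan-2-one; 11 1-chloro-3-methylbut-2-ene (prenyl chloride)
Product: 13 (1R,5R)-1,5-dimethyl-2-(3-methylbut-2-en-1-yl)bicyclo[3.3.0]octane-2,3-diol (C2/C3 epimers), via prenylbarium chloride 12 (not isolated)
Conditions: BaI2, lithium biphenylide, THF, rt; 11 (3.5 equiv), −78 °C; then 10, −78 → −40 °C; aq NH4Cl
Reagents that add atoms: 1-chloro-3-methylbut-2-ene 11, CC(C)=CCCl
Why: Allylbarium carbonyl allylation: prenylbarium chloride made and kept at −78 °C reacts through its unsubstituted α-carbon, so after one equivalent is spent on the hydroxyl the alkoxy ketone should take up the linear prenyl group; the new carbinol configuration is irrelevant because the C2–C3 bond is cut next.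

Step 5
Reactants: 13 (1R,5R)-1,5-dimethyl-2-(3-methylbut-2-en-1-yl)bicyclo[3.3.0]octane-2,3-diol
Product: 14 2-[(1R,2R)-1,2-dimethyl-2-(4-methylpent-3-enoyl)cyclopentyl]acetaldehyde
Conditions: Pb(OAc)4, CH2Cl2, 0 °C
Reagents that add atoms: none
Why: Criegee glycol cleavage through a cyclic lead(IV) diester, which accepts cis- and trans-cyclopentanediols and spares the trisubstituted alkene, turns the tertiary carbinol into the prenyl ketone and C3 into the aldehyde without touching the two quaternary stereocentres.

Step 6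
Reactants: 15 4-methoxy-2-methylphenol
Product: 16 2-bromo-4-methoxy-6-methylphenol
Conditions: NBS, i-Pr2NH (10 mol%), CH2Cl2, 0 °C
Reagents that add atoms: N-bromosuccinimide, O=C1CCC(=O)N1Br
Why: Amine-mediated ortho-bromination of a free phenol (electrophilic aromatic substitution): the para position carries OMe and one ortho position carries methyl, so bromine should enter at the remaining ortho carbon.

Step 7
Reactants: 16 2-bromo-4-methoxy-6-methylphenol; 6 iodomethane
Product: 17 1-bromo-2,5-dimethoxy-3-methylbenzene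
Conditions: MeI, K2CO3, acetone, reflux
Reagents that add atoms: iodomethane 6, CI
Why: Williamson ether synthesis on the phenoxide gives a p-dimethoxyarene that withstands the organometallic steps and can be unmasked oxidatively at the end.

Step 8
Reactants: 17 1-bromo-2,5-dimethoxy-3-methylbenzene; 18 2-methyl-2-vinyloxirane
Product: 20 (E)-4-(2,5-dimethoxy-3-methylphenyl)-2-methylbut-2-en-1-ol, via (2,5-dimethoxy-3-methylphenyl)magnesium bromide 19 (not isolated)
Conditions: Mg, THF, 50 °C; then CuI (10 mol%), 18, THF, −30 °C; aq NH4Cl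
Reagents that add atoms: 2-methyl-2-vinyloxirane 18, CC1(C=C)CO1
Why: Copper-catalysed SN2′ opening of a vinyl oxirane by an aryl Grignard reagent: the arylcopper species attacks the vinyl terminus with displacement of the epoxide oxygen, and the s-trans conformer of the vinyl oxirane should give mainly the (E)-trisubstituted allylic alcohol, with minor isomers to be removed by chromatography.

Step 9
Reactants: 20 (E)-4-(2,5-dimethoxy-3-methylphenyl)-2-methylbut-2-en-1-ol
Product: 22 1-[(E)-4-chloro-3-methylbut-2-en-1-yl]-2,5-dimethoxy-3-methylbenzene, via allylic mesylate 21 (not isolated)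
Conditions: MsCl, s-collidine, LiCl, DMF, 0 °C
Reagents that add atoms: lithium chloride, [Li+].[Cl-]
Why: In-situ mesylation and SN2 displacement by chloride at the primary allylic carbon under buffered conditions should give the primary chloride without allylic transposition or loss of alkene geometry.

Step 10
Reactants: 14 2-[(1R,2R)-1,2-dimethyl-2-(4-methylpent-3-enoyl)cyclopentyl]acetaldehyde; 22 1-[(E)-4-chloro-3-methylbut-2-en-1-yl]-2,5-dimethoxy-3-methylbenzene
Product: 24 1-[(1R,2R)-2-[(E)-6-(2,5-dimethoxy-3-methylphenyl)-2-hydroxy-4-methylhex-4-en-1-yl]-1,2-dimethylcyclopentyl]-4-methylpent-3-en-1-one (carbinol epimers), via aryl-allylbarium chloride 23 (not isolated)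
Conditions: BaI2, lithium biphenylide, THF, rt; 22, −78 °C; then 14, −78 °C; aq NH4Cl
Reagents that add atoms: none
Why: Allylbarium carbonyl allylation: reagent 23, generated at −78 °C where it keeps its E geometry, should attack through its α-CH2 and react with the aldehyde much faster than with the hindered α-quaternary ketone; the carbinol configuration is uncontrolled and is erased by the next oxidation.

Step 11
Reactants: 24 1-[(1R,2R)-2-[(E)-6-(2,5-dimethoxy-3-methylphenyl)-2-hydroxy-4-methylhex-4-en-1-yl]-1,2-dimethylcyclopentyl]-4-methylpent-3-en-1-one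
Product: 25 (E)-1-[(1R,2R)-1,2-dimethyl-2-(4-methylpent-3-enoyl)cyclopentyl]-6-(2,5-dimethoxy-3-methylphenyl)-4-methylhex-4-en-2-one
Conditions: DMP, pyridine, CH2Cl2, 0 °C → rt
Reagents that add atoms: none
Why: Dess–Martin oxidation under pyridine-buffered, non-enolising conditions converts the secondary homoallylic alcohol into the ketone while the β,γ-alkene stays out of conjugation, and the quaternary stereocentres cannot epimerise.

Step 12
Reactants: 25 (E)-1-[(1R,2R)-1,2-dimethyl-2-(4-methylpent-3-enoyl)cyclopentyl]-6-(2,5-dimethoxy-3-methylphenyl)-4-methylhex-4-en-2-one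
Product: 27 (E)-1-[(1R,2R)-1,2-dimethyl-2-(4-methylpent-3-enoyl)cyclopentyl]-6-(2,5-dihydroxy-3-methylphenyl)-4-methylhex-4-en-2-one, via quinone 26 (not isolated)
Conditions: CAN, MeCN–H2O, 0 °C; then EtOAc, sat. aq Na2S2O4, rt
Reagents that add atoms: water, O
Why: Oxidative demethylation of the p-dimethoxyarene by Ce(IV) (single-electron oxidation, water attack at both ipso carbons, loss of methanol) gives quinone 26, which dithionite reduces directly to the hydroquinone; short contact at 0 °C should spare the trisubstituted alkenes and the β,γ-unsaturated ketones.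

Compound list
1 | cyclopentene | C1=CCCC1 | starting material
2 | acrylic acid | C=CC(=O)O | starting material
3 | 1-(cyclopent-1-en-1-yl)prop-2-en-1-one (cyclopent-1-enyl vinyl ketone) | C=CC(=O)C1=CCCC1 | intermediate
4 | bicyclo[3.3.0]oct-1(5)-en-2-one | O=C1CCC2=C1CCC2 | intermediate
5 | methylmagnesium bromide | C[Mg]Br | starting material
6 | iodomethane | CI | starting material
7 | bromomagnesium (5R)-5-methylbicyclo[3.3.0]oct-1-en-2-olate | Br[Mg]OC1=C2CCC[C@]2(C)CC1 | intermediate
8 | (1R,5R)-1,5-dimethylbicyclo[3.3.0]octan-2-one | O=C1[C@]2(C)CCC[C@]2(C)CC1 | intermediate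
9 | potassium (1R,5R)-1,5-dimethylbicyclo[3.3.0]oct-2-en-2-olate | [K+].[O-]C=1[C@]2(C)CCC[C@]2(C)CC=1 | intermediate
10 | (1R,5R)-3-hydroxy-1,5-dimethylbicyclo[3.3.0]octan-2-one (C3 epimers) | O=C1[C@]2(C)CCC[C@]2(C)CC1O | intermediate
11 | 1-chloro-3-methylbut-2-ene (prenyl chloride) | CC(C)=CCCl | starting material
12 | prenylbarium chloride | CC(C)=CC[Ba]Cl | intermediate
13 | (1R,5R)-1,5-dimethyl-2-(3-methylbut-2-en-1-yl)bicyclo[3.3.0]octane-2,3-diol (C2/C3 epimers) | CC(C)=CCC1(O)[C@]2(C)CCC[C@]2(C)CC1O | intermediate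
14 | 2-[(1R,2R)-1,2-dimethyl-2-(4-methylpent-3-enoyl)cyclopentyl]acetaldehyde | CC(C)=CCC(=O)[C@]1(C)CCC[C@]1(C)CC=O | intermediate
15 | 4-methoxy-2-methylphenol | COc1ccc(O)c(C)c1 | starting material
16 | 2-bromo-4-methoxy-6-methylphenol | COc1cc(C)c(O)c(Br)c1 | intermediate
17 | 1-bromo-2,5-dimethoxy-3-methylbenzene | COc1cc(C)c(OC)c(Br)c1 | intermediate
18 | 2-methyl-2-vinyloxirane (racemic) | CC1(C=C)CO1 | starting material
19 | (2,5-dimethoxy-3-methylphenyl)magnesium bromide | COc1cc(C)c(OC)c([Mg]Br)c1 | intermediate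
20 | (E)-4-(2,5-dimethoxy-3-methylphenyl)-2-methylbut-2-en-1-ol | OC/C(C)=C/Cc1cc(OC)cc(C)c1OC | intermediate
21 | (E)-4-(2,5-dimethoxy-3-methylphenyl)-2-methylbut-2-en-1-yl methanesulfonate | CS(=O)(=O)OC/C(C)=C/Cc1cc(OC)cc(C)c1OC | intermediate
22 | 1-[(E)-4-chloro-3-methylbut-2-en-1-yl]-2,5-dimethoxy-3-methylbenzene | ClC/C(C)=C/Cc1cc(OC)cc(C)c1OC | intermediate
23 | [(E)-4-(2,5-dimethoxy-3-methylphenyl)-2-methylbut-2-en-1-yl]barium chloride | Cl[Ba]C/C(C)=C/Cc1cc(OC)cc(C)c1OC | intermediate
24 | 1-[(1R,2R)-2-[(E)-6-(2,5-dimethoxy-3-methylphenyl)-2-hydroxy-4-methylhex-4-en-1-yl]-1,2-dimethylcyclopentyl]-4-methylpent-3-en-1-one (carbinol epimers) | CC(C)=CCC(=O)[C@]1(C)CCC[C@]1(C)CC(O)C/C(C)=C/Cc1cc(OC)cc(C)c1OC | intermediate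
25 | (E)-1-[(1R,2R)-1,2-dimethyl-2-(4-methylpent-3-enoyl)cyclopentyl]-6-(2,5-dimethoxy-3-methylphenyl)-4-methylhex-4-en-2-one | CC(C)=CCC(=O)[C@]1(C)CCC[C@]1(C)CC(=O)C/C(C)=C/Cc1cc(OC)cc(C)c1OC | intermediate
26 | 2-[(E)-6-[(1R,2R)-1,2-dimethyl-2-(4-methylpent-3-enoyl)cyclopentyl]-3-methyl-5-oxohex-2-en-1-yl]-6-methyl-1,4-benzoquinone | CC(C)=CCC(=O)[C@]1(C)CCC[C@]1(C)CC(=O)C/C(C)=C/CC1=CC(=O)C=C(C)C1=O | intermediate
27 | (E)-1-[(1R,2R)-1,2-dimethyl-2-(4-methylpent-3-enoyl)cyclopentyl]-6-(2,5-dihydroxy-3-methylphenyl)-4-methylhex-4-en-2-one | CC(C)=CCC(=O)[C@]1(C)CCC[C@]1(C)CC(=O)C/C(C)=C/Cc1cc(O)cc(C)c1O | target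

Total step count: 12. Longest linear sequence: 8 steps (1–5, then 10–12); the aryl-allyl chloride branch (steps 6–9) joins at step 10.

Steps most likely to fail

1. Step 2. The chiral copper catalyst may not turn over on the tetrasubstituted enone, so uncatalysed 1,2-addition could take over. Face discrimination may be poor, or proton transfer may move the enolate to C3 before methylation. Fallback with known chemistry, setting out from 4: stoichiometric lithium dimethylcuprate (MeLi, CuI, Et2O, 0 °C) followed by MeI/HMPA should give racemic cis-1,5-dimethylbicyclo[3.3.0]octan-2-one F1. Addition of lithiated (S)-N,S-dimethyl-S-phenylsulfoximine (n-BuLi, THF, −78 °C) should give two diastereomeric β-hydroxysulfoximines to be separated on silica: the adduct of the (1R,5R)-ketone, (1R,5R)-1,5-dimethyl-2-{[(S)-N-methyl-S-phenylsulfonimidoyl]methyl}bicyclo[3.3.0]octan-2-ol F2, and the adduct of the (1S,5S)-ketone, (1S,5S)-1,5-dimethyl-2-{[(S)-N-methyl-S-phenylsulfonimidoyl]methyl}bicyclo[3.3.0]octan-2-ol F3. Thermolysis of F2 (toluene, reflux) reverses the addition and comes back to the route at 8.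

2. Step 4. The basic prenylbarium may enolise the hindered alkoxy ketone instead of adding, or attack may occur through the γ-carbon to give the reverse-prenyl carbinol. Fallback from 10: excess allylmagnesium bromide (THF, −78 → 0 °C), which has no regiochemical ambiguity, should give (1R,5R)-2-allyl-1,5-dimethylbicyclo[3.3.0]octane-2,3-diol F4. Cross-metathesis of F4 with 2-methylbut-2-ene (second-generation ruthenium benzylidene catalyst, CH2Cl2, 40 °C) converts allyl into prenyl and comes back to the route at 13.

3. Step 10. Proton transfer from the enolisable aldehyde or from the doubly activated CH2 of the prenyl ketone may quench the basic allylbarium, α-regiocontrol or E geometry may erode if the reagent warms, and homocoupling may occur while the reagent forms. Fallback from 22: displacement with sodium benzenesulfinate (DMF, rt) should give 1-[(E)-3-methyl-4-(phenylsulfonyl)but-2-en-1-yl]-2,5-dimethoxy-3-methylbenzene F5. Its α-sulfonyl anion (n-BuLi, THF, −78 °C) adds through the sulfonyl-bearing carbon to aldehyde 14 to give the β-hydroxy sulfone 1-[(1R,2R)-2-[(E)-6-(2,5-dimethoxy-3-methylphenyl)-2-hydroxy-4-methyl-3-(phenylsulfonyl)hex-4-en-1-yl]-1,2-dimethylcyclopentyl]-4-methylpent-3-en-1-one F6. Dess–Martin oxidation gives the β-keto sulfone (E)-1-[(1R,2R)-1,2-dimethyl-2-(4-methylpent-3-enoyl)cyclopentyl]-6-(2,5-dimethoxy-3-methylphenyl)-4-methyl-3-(phenylsulfonyl)hex-4-en-2-one F7, and reductive desulfonylation (SmI2, THF–MeOH, −78 °C) comes back to the route at 25.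

Further compounds
F1 | step 2 | racemic cis-1,5-dimethylbicyclo[3.3.0]octan-2-one | O=C1[C@]2(C)CCC[C@]2(C)CC1.O=C1[C@@]2(C)CCC[C@@]2(C)CC1
F2 | step 2 | (1R,5R)-1,5-dimethyl-2-{[(S)-N-methyl-S-phenylsulfonimidoyl]methyl}bicyclo[3.3.0]octan-2-ol | OC1(C[S@@](=O)(=NC)c3ccccc3)[C@]2(C)CCC[C@]2(C)CC1
F3 | step 2 | (1S,5S)-1,5-dimethyl-2-{[(S)-N-methyl-S-phenylsulfonimidoyl]methyl}bicyclo[3.3.0]octan-2-ol | OC1(C[S@@](=O)(=NC)c3ccccc3)[C@@]2(C)CCC[C@@]2(C)CC1
F4 | step 4 | (1R,5R)-2-allyl-1,5-dimethylbicyclo[3.3.0]octane-2,3-diol (C2/C3 epimers) | C=CCC1(O)[C@]2(C)CCC[C@]2(C)CC1O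
F5 | step 10 | 1-[(E)-3-methyl-4-(phenylsulfonyl)but-2-en-1-yl]-2,5-dimethoxy-3-methylbenzene | O=S(=O)(C/C(C)=C/Cc1cc(OC)cc(C)c1OC)c1ccccc1
F6 | step 10 | 1-[(1R,2R)-2-[(E)-6-(2,5-dimethoxy-3-methylphenyl)-2-hydroxy-4-methyl-3-(phenylsulfonyl)hex-4-en-1-yl]-1,2-dimethylcyclopentyl]-4-methylpent-3-en-1-one | CC(C)=CCC(=O)[C@]1(C)CCC[C@]1(C)CC(O)C(/C(C)=C/Cc1cc(OC)cc(C)c1OC)S(=O)(=O)c1ccccc1
F7 | step 10 | (E)-1-[(1R,2R)-1,2-dimethyl-2-(4-methylpent-3-enoyl)cyclopentyl]-6-(2,5-dimethoxy-3-methylphenyl)-4-methyl-3-(phenylsulfonyl)hex-4-en-2-one | CC(C)=CCC(=O)[C@]1(C)CCC[C@]1(C)CC(=O)C(/C(C)=C/Cc1cc(OC)cc(C)c1OC)S(=O)(=O)c1ccccc1
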